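**Retrosynthetic overview**
1. The target is two 3-methylisochroman-1-ones joined by the C4–O–C6′ ether (unprimed unit: lactone ring A, 3R,4S, trans; primed unit: lactone ring B, 3′R,4′R, cis); the last operation removes three MOM ethers.
2. The strategy rests on ring B being a benzoate (C8a′–C1′(=O)–O2′) of a lactaldehyde unit (O2′–C3′(CH3)–C4′). With O2′ and C3′ in place as an ester, only the C4a′–C4′ bond and the C4′ carbinol are missing, so an aryl iodide at C4a′ is closed onto the tethered aldehyde (Nozaki–Hiyama–Kishi) and ring B forms last.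
3. The C4–O6′ ether comes from Mitsunobu inversion of the cis alcohol 15 by phenol 10; 15 (ring A) is made first by the same closure on the simple benzoate 13.
4. Both arenes come from one acid 8 (2-methoxyresorcinol: C–H borylation/iodination at C5, Vilsmeier formylation, chlorite oxidation). C3 and C3′ come from (S)-but-3-en-2-ol by Mitsunobu esterification with inversion, its vinyl group being the masked aldehyde carbon C4/C4′.

Key step: step 13

Remark: iodination of a 2,4-dioxygenated benzoate would go to C5′ (ortho/para to oxygen) and not to C4a′, so iodine is placed on the symmetric resorcinol before the carboxyl carbon is added.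

Step 1
Reactants: 1 2-methoxyresorcinol
Product: 2 2-methoxy-1,3-bis(methoxymethoxy)benzene
Conditions: MOMCl, i-Pr2NEt, CH2Cl2, 0 °C → rt
Reagents that add atoms: chloromethyl methyl ether, COCCl
Why: Base-mediated O-alkylation (MOM ether formation) masks both phenols so that the iridium catalyst of the next step meets no O–H bond.

Step 2
Reactants: 2 2-methoxy-1,3-bis(methoxymethoxy)benzene
Product: 4 5-iodo-2-methoxy-1,3-bis(methoxymethoxy)benzene, via pinacol arylboronate 3 (not isolated)
Conditions: [Ir(OMe)(cod)]2 (1.5 mol %), 4,4′-di-tert-butyl-2,2′-bipyridine, B2pin2, THF, 80 °C; then CuI (10 mol %), 1,10-phenanthroline, KI, MeOH/H2O, air, 80 °C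
Reagents that add atoms: bis(pinacolato)diboron, CC1(C)OB(OC1(C)C)B1OC(C)(C)C(C)(C)O1 (boron held in 3 only); potassium iodide, [K+].[I-]
Why: Iridium-catalysed C–H borylation is sterically controlled and C5–H is the only ring hydrogen without an ortho substituent, so boronate 3 should form there alone, and copper-mediated iododeboronation then exchanges boron for iodine at the same carbon by transmetalation instead of electrophilic attack at C4/C6.

Step 3
Reactants: 4 5-iodo-2-methoxy-1,3-bis(methoxymethoxy)benzene
Product: 5 5-iodo-2-methoxybenzene-1,3-diol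
Conditions: HCl (3 M aq.), MeOH, 50 °C
Reagents that add atoms: none
Why: Acid-catalysed acetal exchange with methanol (MOM cleavage) frees the two phenols, which are needed to activate the ring for formylation and to tell the two oxygens apart afterwards; the aryl iodide is inert to dilute acid.

Step 4
Reactants: 5 5-iodo-2-methoxybenzene-1,3-diol
Product: 7 2,4-dihydroxy-6-iodo-3-methoxybenzaldehyde, via aryl iminium chloride 6 (not isolated)
Conditions: POCl3, DMF, MeCN, 0 °C → rt; then H2O, 50 °C
Reagents that add atoms: N,N-dimethylformamide, CN(C)C=O (formyl carbon); water, O (formyl oxygen)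
Why: Vilsmeier–Haack formylation: the chloroiminium ion attacks one of the two equivalent free positions (ortho to one hydroxyl, para to the other) to give iminium salt 6, water then releases the aldehyde, and the new carbonyl group deactivates the ring against a second attack.

Step 5
Reactants: 7 2,4-dihydroxy-6-iodo-3-methoxybenzaldehyde
Product: 8 2,4-dihydroxy-6-iodo-3-methoxybenzoic acid
Conditions: NaClO2, NaH2PO4, H2NSO3H, THF/H2O, 0 °C
Reagents that add atoms: sodium chlorite, [Na+].[O-]Cl=O
Why: Lindgren (Pinnick-type) chlorite oxidation turns the aldehyde into the acid under mildly acidic conditions, with sulfamic acid trapping hypochlorous acid before it can chlorinate the free C5 position of the phenol.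

Step 6
Reactants: 8 2,4-dihydroxy-6-iodo-3-methoxybenzoic acid; 9 (S)-but-3-en-2-ol
Product: 10 (R)-but-3-en-2-yl 2,4-dihydroxy-6-iodo-3-methoxybenzoate
Conditions: PPh3 (1.0 equiv), DIAD (1.0 equiv), THF, 0 °C → rt
Reagents that add atoms: none
Why: Mitsunobu esterification: with one equivalent of reagents only the carboxylic acid is acidic enough to protonate the betaine, and its carboxylate displaces the oxyphosphonium group of 9 in an SN2 step with inversion, so the (S)-carbinol becomes the (R)-configured ester carbon that will be C3 and C3′; alkylation at the carboxylate oxygen is not slowed by the two ortho substituents.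

Step 7
Reactants: 10 (R)-but-3-en-2-yl 2,4-dihydroxy-6-iodo-3-methoxybenzoate
Product: 11 (R)-but-3-en-2-yl 6-iodo-3-methoxy-2,4-bis(methoxymethoxy)benzoate
Conditions: MOMCl, i-Pr2NEt, n-Bu4NI (cat.), CH2Cl2, 0 → 40 °C
Reagents that add atoms: chloromethyl methyl ether, COCCl
Why: MOM ether formation on both phenols (iodide catalysis and warming are needed for the hydrogen-bonded 2-OH) removes the acidic protons that would quench the arylchromium reagent.

Step 8
Reactants: 11 (R)-but-3-en-2-yl 6-iodo-3-methoxy-2,4-bis(methoxymethoxy)benzoate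
Product: 13 (R)-1-oxopropan-2-yl 6-iodo-3-methoxy-2,4-bis(methoxymethoxy)benzoate, via diol 12 (not isolated)
Conditions: OsO4 (2 mol %), NaIO4, 2,6-lutidine, dioxane/H2O, rt; then azeotropic drying (toluene)
Reagents that add atoms: sodium periodate, [Na+].[O-]I(=O)(=O)=O (terminal oxidant; its oxygen reaches the aldehyde through OsO4, O=[Os](=O)(=O)=O)
Why: Lemieux–Johnson cleavage: OsO4 dihydroxylates the terminal alkene to diol 12 and periodate cleaves it to the α-acyloxy aldehyde, lutidine keeping the medium near neutral so that the adjacent (R) centre is not enolised; the arene, the aryl iodide and the MOM ethers are inert.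

Step 9
Reactants: 13 (R)-1-oxopropan-2-yl 6-iodo-3-methoxy-2,4-bis(methoxymethoxy)benzoate
Product: 15 (3R,4R)-4-hydroxy-7-methoxy-6,8-bis(methoxymethoxy)-3-methylisochroman-1-one, via arylchromium dichloride 14 (not isolated)
Conditions: CrCl2 (6 equiv), NiCl2 (5 mol %), degassed DMF, 25 °C, 0.005 M, slow addition of 13; pH 7 buffer
Reagents that add atoms: none
Why: Intramolecular Nozaki–Hiyama–Kishi coupling: zerovalent nickel inserts into the C–I bond, the aryl group passes to trivalent chromium (14) and adds 6-exo-trig to the tethered aldehyde, closing lactone ring A with C4 expected cis to the C3 methyl (3R,4R) through the half-chair transition state described under step 13 (methyl pseudo-equatorial, O–Cr pseudo-axial away from C5–H).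

Step 10
Reactants: 15 (3R,4R)-4-hydroxy-7-methoxy-6,8-bis(methoxymethoxy)-3-methylisochroman-1-one; 10 (R)-but-3-en-2-yl 2,4-dihydroxy-6-iodo-3-methoxybenzoate
Product: 16 (R)-but-3-en-2-yl 2-hydroxy-6-iodo-3-methoxy-4-{[(3R,4S)-7-methoxy-6,8-bis(methoxymethoxy)-3-methyl-1-oxoisochroman-4-yl]oxy}benzoate
Conditions: PPh3, DIAD, toluene, 0 °C → rt (10 in 1.5-fold excess)
Reagents that add atoms: none
Why: Mitsunobu etherification: the oxyphosphonium group at benzylic C4 is displaced by the 4-phenoxide of 10 (the 2-OH is hydrogen-bonded to the ester and hindered) in an SN2 step with inversion, turning (4R) into (4S) and giving the trans ether, while the ortho lactone carbonyl disfavours ionisation at C4.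

Step 11
Reactants: 16 (R)-but-3-en-2-yl 2-hydroxy-6-iodo-3-methoxy-4-{[(3R,4S)-7-methoxy-6,8-bis(methoxymethoxy)-3-methyl-1-oxoisochroman-4-yl]oxy}benzoate
Product: 17 (R)-but-3-en-2-yl 6-iodo-3-methoxy-2-(methoxymethoxy)-4-{[(3R,4S)-7-methoxy-6,8-bis(methoxymethoxy)-3-methyl-1-oxoisochroman-4-yl]oxy}benzoate
Conditions: MOMCl, i-Pr2NEt, n-Bu4NI (cat.), CH2Cl2, 0 → 40 °C
Reagents that add atoms: chloromethyl methyl ether, COCCl
Why: MOM ether formation on the remaining hydrogen-bonded phenol under iodide-catalysed amine-base conditions, which leave the lactone, the allylic ester and the benzylic ether untouched.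

Step 12
Reactants: 17 (R)-but-3-en-2-yl 6-iodo-3-methoxy-2-(methoxymethoxy)-4-{[(3R,4S)-7-methoxy-6,8-bis(methoxymethoxy)-3-methyl-1-oxoisochroman-4-yl]oxy}benzoate
Product: 19 (R)-1-oxopropan-2-yl 6-iodo-3-methoxy-2-(methoxymethoxy)-4-{[(3R,4S)-7-methoxy-6,8-bis(methoxymethoxy)-3-methyl-1-oxoisochroman-4-yl]oxy}benzoate, via diol 18 (not isolated)
Conditions: OsO4 (2 mol %), NaIO4, 2,6-lutidine, dioxane/H2O, rt; then azeotropic drying (toluene)
Reagents that add atoms: sodium periodate, [Na+].[O-]I(=O)(=O)=O (terminal oxidant; its oxygen reaches the aldehyde through OsO4, O=[Os](=O)(=O)=O)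
Why: Lemieux–Johnson cleavage of the only alkene (via diol 18) unmasks the C4′ aldehyde next to the (R) ester carbon under near-neutral conditions that the lactone, the MOM ethers, the aryl iodide and the benzylic ether tolerate.

Step 13
Reactants: 19 (R)-1-oxopropan-2-yl 6-iodo-3-methoxy-2-(methoxymethoxy)-4-{[(3R,4S)-7-methoxy-6,8-bis(methoxymethoxy)-3-methyl-1-oxoisochroman-4-yl]oxy}benzoate
Product: 21 (3R,4S)-4-{[(3R,4R)-4-hydroxy-7-methoxy-8-(methoxymethoxy)-3-methyl-1-oxoisochroman-6-yl]oxy}-7-methoxy-6,8-bis(methoxymethoxy)-3-methylisochroman-1-one, via arylchromium dichloride 20 (not isolated)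
Conditions: CrCl2 (6 equiv), NiCl2 (5 mol %), degassed DMF, 25 °C, 0.005 M, slow addition of 19; pH 7 buffer at 0 °C
Reagents that add atoms: none
Why: Zerovalent nickel, formed from NiCl2 by CrCl2, inserts into the C4a′–I bond and passes the aryl group to trivalent chromium; arylchromium 20 then adds to the tethered aldehyde through a four-centre C–Cr/C=O transition state, and work-up frees the alcohol from its chromium alkoxide. The closest known reaction type is the intramolecular Nozaki–Hiyama–Kishi coupling of an aryl iodide with an aldehyde. Lactone ring B closes 6-exo-trig across the C8a′ ester, which first has to turn into its s-trans rotamer, so 19 is added slowly at high dilution to let the long-lived arylchromium wait for that rotamer and to hold back intermolecular addition. C4′ is set by the C3′ stereocentre in a half-chair transition state with the C3′ methyl pseudo-equatorial (anti to the forming C4a′–C4′ bond) and the aldehyde oxygen bridging to chromium on a face of the arene, since an in-plane exit of chromium is blocked by C5′–H; the new C–O bond is then pseudo-axial and cis to the methyl (3′R,4′R). The step needs 3′,4′-cis selectivity, which rests on this peri C5′–H effect and the equatorial methyl, and chemoselectivity, which rests on the low basicity of arylchromium reagents toward lactone ring A, the ester tether and the benzylic aryl ether. The competing pathways are an anti (Cornforth-type) alignment of C4′=O with C3′–O2′ and a diaxial arrangement, both of which lead to the 3′,4′-trans epimer.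

Step 14
Reactants: 21 (3R,4S)-4-{[(3R,4R)-4-hydroxy-7-methoxy-8-(methoxymethoxy)-3-methyl-1-oxoisochroman-6-yl]oxy}-7-methoxy-6,8-bis(methoxymethoxy)-3-methylisochroman-1-one
Product: 22 (3R,4S)-6,8-dihydroxy-4-{[(3R,4R)-4,8-dihydroxy-7-methoxy-3-methyl-1-oxoisochroman-6-yl]oxy}-7-methoxy-3-methylisochroman-1-one (CNP0139537.4)
Conditions: HCl (3 M aq.), MeOH/THF, 40 °C
Reagents that add atoms: none
Why: Acid-catalysed acetal exchange removes the three aryl MOM ethers, while the benzylic C4–OAr and C4′–OH bonds should resist ionisation because each benzylic carbon has an ortho lactone carbonyl and a β-oxygen, and the δ-lactones are stable to dilute acid.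

**Compound list**
1 | 2-methoxyresorcinol | COc1c(O)cccc1O | starting material
2 | 2-methoxy-1,3-bis(methoxymethoxy)benzene | COCOc1cccc(OCOC)c1OC | intermediate
3 | 2-[4-methoxy-3,5-bis(methoxymethoxy)phenyl]-4,4,5,5-tetramethyl-1,3,2-dioxaborolane (not isolated) | COCOc1cc(B2OC(C)(C)C(C)(C)O2)cc(OCOC)c1OC | intermediate
4 | 5-iodo-2-methoxy-1,3-bis(methoxymethoxy)benzene | COCOc1cc(I)cc(OCOC)c1OC | intermediate
5 | 5-iodo-2-methoxybenzene-1,3-diol | COc1c(O)cc(I)cc1O | intermediate
6 | N-[(2,4-dihydroxy-6-iodo-3-methoxyphenyl)methylidene]-N-methylmethanaminium chloride (not isolated) | C[N+](C)=Cc1c(I)cc(O)c(OC)c1O.[Cl-] | intermediate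
7 | 2,4-dihydroxy-6-iodo-3-methoxybenzaldehyde | O=Cc1c(I)cc(O)c(OC)c1O | intermediate
8 | 2,4-dihydroxy-6-iodo-3-methoxybenzoic acid | OC(=O)c1c(I)cc(O)c(OC)c1O | intermediate
9 | (S)-but-3-en-2-ol | C[C@H](O)C=C | starting material
10 | (R)-but-3-en-2-yl 2,4-dihydroxy-6-iodo-3-methoxybenzoate | COc1c(O)cc(I)c(C(=O)O[C@H](C)C=C)c1O | intermediate
11 | (R)-but-3-en-2-yl 6-iodo-3-methoxy-2,4-bis(methoxymethoxy)benzoate | COCOc1cc(I)c(C(=O)O[C@H](C)C=C)c(OCOC)c1OC | intermediate
12 | (2R)-3,4-dihydroxybutan-2-yl 6-iodo-3-methoxy-2,4-bis(methoxymethoxy)benzoate, both C3 epimers (not isolated) | COCOc1cc(I)c(C(=O)O[C@H](C)C(O)CO)c(OCOC)c1OC | intermediate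
13 | (R)-1-oxopropan-2-yl 6-iodo-3-methoxy-2,4-bis(methoxymethoxy)benzoate | COCOc1cc(I)c(C(=O)O[C@H](C)C=O)c(OCOC)c1OC | intermediate
14 | arylchromium dichloride from 13, chromium in place of iodine (not isolated) | COCOc1cc([Cr](Cl)Cl)c(C(=O)O[C@H](C)C=O)c(OCOC)c1OC | intermediate
15 | (3R,4R)-4-hydroxy-7-methoxy-6,8-bis(methoxymethoxy)-3-methylisochroman-1-one | COCOc1cc2c(c(OCOC)c1OC)C(=O)O[C@H](C)[C@@H]2O | intermediate
16 | (R)-but-3-en-2-yl 2-hydroxy-6-iodo-3-methoxy-4-{[(3R,4S)-7-methoxy-6,8-bis(methoxymethoxy)-3-methyl-1-oxoisochroman-4-yl]oxy}benzoate | COc1c(OCOC)cc2c(c1OCOC)C(=O)O[C@H](C)[C@H]2Oc1cc(I)c(C(=O)O[C@H](C)C=C)c(O)c1OC | intermediate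
17 | (R)-but-3-en-2-yl 6-iodo-3-methoxy-2-(methoxymethoxy)-4-{[(3R,4S)-7-methoxy-6,8-bis(methoxymethoxy)-3-methyl-1-oxoisochroman-4-yl]oxy}benzoate | COc1c(OCOC)cc2c(c1OCOC)C(=O)O[C@H](C)[C@H]2Oc1cc(I)c(C(=O)O[C@H](C)C=C)c(OCOC)c1OC | intermediate
18 | (2R)-3,4-dihydroxybutan-2-yl ester corresponding to 17, both C3 epimers of the diol (not isolated) | COc1c(OCOC)cc2c(c1OCOC)C(=O)O[C@H](C)[C@H]2Oc1cc(I)c(C(=O)O[C@H](C)C(O)CO)c(OCOC)c1OC | intermediate
19 | (R)-1-oxopropan-2-yl 6-iodo-3-methoxy-2-(methoxymethoxy)-4-{[(3R,4S)-7-methoxy-6,8-bis(methoxymethoxy)-3-methyl-1-oxoisochroman-4-yl]oxy}benzoate | COc1c(OCOC)cc2c(c1OCOC)C(=O)O[C@H](C)[C@H]2Oc1cc(I)c(C(=O)O[C@H](C)C=O)c(OCOC)c1OC | intermediate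
20 | arylchromium dichloride from 19, chromium in place of iodine (not isolated) | COc1c(OCOC)cc2c(c1OCOC)C(=O)O[C@H](C)[C@H]2Oc1cc([Cr](Cl)Cl)c(C(=O)O[C@H](C)C=O)c(OCOC)c1OC | intermediate
21 | (3R,4S)-4-{[(3R,4R)-4-hydroxy-7-methoxy-8-(methoxymethoxy)-3-methyl-1-oxoisochroman-6-yl]oxy}-7-methoxy-6,8-bis(methoxymethoxy)-3-methylisochroman-1-one | COc1c(OCOC)cc2c(c1OCOC)C(=O)O[C@H](C)[C@H]2Oc1cc2c(c(OCOC)c1OC)C(=O)O[C@H](C)[C@@H]2O | intermediate
22 | (3R,4S)-6,8-dihydroxy-4-{[(3R,4R)-4,8-dihydroxy-7-methoxy-3-methyl-1-oxoisochroman-6-yl]oxy}-7-methoxy-3-methylisochroman-1-one | COc1c(O)cc2c(c1O)C(=O)O[C@H](C)[C@H]2Oc1cc2c(c(O)c1OC)C(=O)O[C@H](C)[C@@H]2O | target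

**Step count**
Total: 14 steps. Longest linear sequence: 14 steps (steps 1–14; compound 10 feeds both step 7 and step 10, and 9 is purchased).

**Steps most likely to fail**

Step 13 (key ring closure). The facial selectivity at the aldehyde may be poor, because the Cornforth-type and diaxial transition states give the 3′,4′-trans epimer. The closure may also be slow, since it has to pass through the s-trans ester rotamer. The fallback sets the C4′ centre by hydride delivery to a ketone instead of by the C–C bond formation. It sets out from 19: the closure is run as above and the mixture of 21 and its 4′-epimeric alcohol (3′R,4′S) F1 is taken on without separation. Dess–Martin periodinane (NaHCO3, CH2Cl2, 0 °C) should oxidise both to the 4′-ketone F2. Reduction with LiBH(s-Bu)3 in THF at −78 °C, quenched cold with acetic acid, should deliver hydride to the face opposite the C3′ methyl, as with 2-alkyl-1-tetralones, and come back to the route at 21. The cold acidic quench is meant to prevent enolisation at C3′ and translactonisation of the alkoxide.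

Step 10 (ether formation). The activated C4 oxygen may be lost by elimination across C3–C4 to the isocoumarin, or partial ionisation at the benzylic carbon may erode the inversion. The fallback separates activation from displacement. It sets out from 15, which is converted with MsCl and Et3N in CH2Cl2 at −20 °C into the mesylate F3 with retention. F3 is then displaced with inversion by the cesium 4-phenoxide of 10 (Cs2CO3, MeCN, 0 °C → rt), coming back to the route at 16.

Step 9 (first ring closure). The arylchromium may be lost by protonation or intermolecular addition while the ester waits for its s-trans rotamer, or the facial selectivity may be poor. The fallback closes the ring by acylation and sets C4 by reduction. It sets out from 13: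
- Pinnick oxidation (NaClO2, NaH2PO4, 2-methyl-2-butene, t-BuOH/H2O) should give the acid F4.
- Coupling with MeNHOMe·HCl (EDC, HOBt, N-methylmorpholine, CH2Cl2, 0 °C) should give the Weinreb amide F5.
- Iodine–magnesium exchange with i-PrMgCl·LiCl in THF at −40 → −10 °C, followed by Parham-type intramolecular acylation, should give the 1,4-dione F6.
- Reduction with LiBH(s-Bu)3 in THF at −78 °C, anti to the C3 methyl, should come back to the route at 15.

**Further compounds**
F1 | step 13 | (3R,4S)-4-{[(3R,4S)-4-hydroxy-7-methoxy-8-(methoxymethoxy)-3-methyl-1-oxoisochroman-6-yl]oxy}-7-methoxy-6,8-bis(methoxymethoxy)-3-methylisochroman-1-one | COc1c(OCOC)cc2c(c1OCOC)C(=O)O[C@H](C)[C@H]2Oc1cc2c(c(OCOC)c1OC)C(=O)O[C@H](C)[C@H]2O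
F2 | step 13 | (R)-6-{[(3R,4S)-7-methoxy-6,8-bis(methoxymethoxy)-3-methyl-1-oxoisochroman-4-yl]oxy}-7-methoxy-8-(methoxymethoxy)-3-methylisochroman-1,4-dione | COc1c(OCOC)cc2c(c1OCOC)C(=O)O[C@H](C)[C@H]2Oc1cc2c(c(OCOC)c1OC)C(=O)O[C@H](C)C2=O
F3 | step 10 | (3R,4R)-7-methoxy-6,8-bis(methoxymethoxy)-3-methyl-1-oxoisochroman-4-yl methanesulfonate | COCOc1cc2c(c(OCOC)c1OC)C(=O)O[C@H](C)[C@@H]2OS(C)(=O)=O
F4 | step 9 | (R)-2-{[6-iodo-3-methoxy-2,4-bis(methoxymethoxy)benzoyl]oxy}propanoic acid | COCOc1cc(I)c(C(=O)O[C@H](C)C(O)=O)c(OCOC)c1OC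
F5 | step 9 | (R)-1-[methoxy(methyl)amino]-1-oxopropan-2-yl 6-iodo-3-methoxy-2,4-bis(methoxymethoxy)benzoate | COCOc1cc(I)c(C(=O)O[C@H](C)C(=O)N(C)OC)c(OCOC)c1OC
F6 | step 9 | (R)-7-methoxy-6,8-bis(methoxymethoxy)-3-methylisochroman-1,4-dione | COCOc1cc2c(c(OCOC)c1OC)C(=O)O[C@H](C)C2=O
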